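**Retrosynthetic overview**
- The C6 allyl group is put on last by α′-alkylation of the bicyclic vinylogous ester; the side chain on C7a directs it trans.
- The side-chain CH2–aryl bond comes from a photoredox/nickel decarboxylative arylation of a butanoic acid with 5-bromo-1,2,3-trimethoxybenzene.
- The dioxolane comes from CH2Br2 bridging of the tertiary C7a oxygen and the neighbouring enol oxygen, after opening a spiro-γ-lactone.
- The quaternary C7a–O bond comes from anodic dearomatisation of (S)-7-hydroxy-4-methyldihydrocoumarin, with water adding anti to the ring methyl.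
- The dihydrocoumarin comes from (R)-β-butyrolactone and a 2,4-dimethoxyphenyl Grignard reagent (SN2, inversion). Ring order: bought arene → δ-lactone → dearomatised ring with spiro-γ-lactone → dioxolane.

Assumption: (R)-β-butyrolactone, the lactone of the biopolymer-derived (R)-3-hydroxybutanoic acid, is bought enantiopure and is the only source of chirality.

**Step 1**
Reactants: 1 1-bromo-2,4-dimethoxybenzene; 2 (R)-β-butyrolactone [(4R)-4-methyloxetan-2-one]
Product: 4 (3S)-3-(2,4-dimethoxyphenyl)butanoic acid, via aryl Grignard reagent 3 (not isolated)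
Conditions: Mg, THF, 40 °C; then CuBr·SMe2 (5 mol %), 2, THF/Me2S, −30 → 0 °C; aq. HCl
Reagents that add atoms: none
Why: Copper-catalysed SN2 opening of the β-lactone at its alkyl C–O bond by the aryl Grignard reagent (β-lactone alkylation) gives the 3-arylbutanoic acid with inversion, so the bought (R) centre becomes the (S) methine of the target side chain.

**Step 2**
Reactants: 4 (3S)-3-(2,4-dimethoxyphenyl)butanoic acid
Product: 6 (4S)-7-hydroxy-4-methyl-3,4-dihydro-2H-chromen-2-one, via dihydroxy acid 5 (not isolated)
Conditions: BBr3 (3 equiv), CH2Cl2, −78 °C → rt; H2O; then TsOH (cat.), PhMe, 80 °C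
Reagents that add atoms: none
Why: BBr3 cleaves both aryl methyl ethers and the ortho phenol then lactonises onto the acid (acid-catalysed dihydrocoumarin formation), which ties the untouched methyl stereocentre into a ring next to the carbon that will become C7a.

**Step 3**
Reactants: 6 (4S)-7-hydroxy-4-methyl-3,4-dihydro-2H-chromen-2-one
Product: 8 (4S,5S)-6-hydroxy-4-methyl-1-oxaspiro[4.5]deca-6,9-diene-2,8-dione, via 4a-hydroxy enol lactone 7 (not isolated)
Conditions: graphite anode, Pt cathode, undivided cell, LiClO4 (0.1 M), KH2PO4 buffer, MeCN/H2O 3:1, 5 mA cm−2, 2.2 F mol−1, 0 °C; then Et3N (cat.), CH2Cl2, rt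
Reagents that add atoms: water, O
Why: Proposed new method: two-electron anodic oxidation of the free phenol gives a phenoxonium ion with its charge para to oxygen at the ring-fusion carbon; the lactone ring is a half-chair with the methyl group pseudoaxial (away from the peri C–H), so water adds axially and anti to it (trans-diaxial OH/CH3), which sets the quaternary carbinol from the bought centre, and Et3N then relays the strained enol-lactone acyl group to the new tertiary oxygen through a five-membered orthoester (O→O acyl shift of a 1,2-diol monoester) to give the stable spiro-γ-lactone with a free vinylogous acid; the closest known chemistry is the anodic or PhI(OAc)2-mediated conversion of p-alkylphenols into p-quinols in aqueous MeCN, which has not been shown on a dihydrocoumarin or coupled to such an acyl relay.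

**Step 4**
Reactants: 8 (4S,5S)-6-hydroxy-4-methyl-1-oxaspiro[4.5]deca-6,9-diene-2,8-dione
Product: 10 (3S)-3-[(7aS)-5-oxo-1,3-benzodioxol-7a(5H)-yl]butanoic acid, via ring-opened dipotassium salt 9 (not isolated)
Conditions: KOH (powdered, 4 equiv), DMSO, rt; then CH2Br2 (1.5 equiv), rt → 40 °C; aq. HCl to pH 4, 0 °C
Reagents that add atoms: potassium hydroxide, [K+].[OH-]; dibromomethane, BrCBr
Why: Hydroxide opens the lactone irreversibly to the carboxylate, the tertiary alkoxide (the hardest and fastest nucleophile in KOH/DMSO) is alkylated first by CH2Br2, and the adjacent enolate oxygen, the only one that can reach, closes the five-membered ring (double Williamson methylenation); no stereocentre is touched.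

**Step 5**
Reactants: 10 (3S)-3-[(7aS)-5-oxo-1,3-benzodioxol-7a(5H)-yl]butanoic acid
Product: 11 (3S)-3-[(7aR)-5-oxo-6,7-dihydro-1,3-benzodioxol-7a(5H)-yl]butanoic acid
Conditions: H2 (1 atm), RhCl(PPh3)3 (5 mol %), PhMe/EtOH 1:1, rt
Reagents that add atoms: none
Why: Homogeneous hydrogenation with RhCl(PPh3)3 reduces only the disubstituted enone C=C of a cross-conjugated dienone (as with steroid 1,4-dien-3-ones) and leaves the alkoxy-substituted alkene and the allylic C–O bond alone, which removes the radical-accepting and reducible dienone before the next step.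

**Step 6**
Reactants: 11 (3S)-3-[(7aR)-5-oxo-6,7-dihydro-1,3-benzodioxol-7a(5H)-yl]butanoic acid; 12 5-bromo-1,2,3-trimethoxybenzene
Product: 13 (7aR)-7a-[(2S)-1-(3,4,5-trimethoxyphenyl)propan-2-yl]-7,7a-dihydro-1,3-benzodioxol-5(6H)-one
Conditions: Ir[dF(CF3)ppy]2(dtbbpy)PF6 (1 mol %), NiCl2(dme) (5 mol %), dtbbpy, phthalimide (1 equiv), Cs2CO3 (1.5 equiv), DMSO, 450 nm LEDs, rt
Reagents that add atoms: none
Why: In this metallaphotoredox decarboxylative arylation the excited iridium photocatalyst oxidises the carboxylate, CO2 is lost, and the primary radical is captured by the aryl–nickel species and reductively eliminated to the C(sp3)–C(sp2) bond; the radical is one carbon away from the stereocentre, so nothing is scrambled.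

**Step 7**
Reactants: 13 (7aR)-7a-[(2S)-1-(3,4,5-trimethoxyphenyl)propan-2-yl]-7,7a-dihydro-1,3-benzodioxol-5(6H)-one
Product: 15 (6R,7aR)-6-allyl-7a-[(2S)-1-(3,4,5-trimethoxyphenyl)propan-2-yl]-7,7a-dihydro-1,3-benzodioxol-5(6H)-one, via lithium enolate 14 (not isolated)
Conditions: LiN(iPr)2 (1.1 equiv), THF, −78 °C; allyl bromide (1.5 equiv), −78 → −30 °C
Reagents that add atoms: allyl bromide, C=CCBr
Why: This is a Stork–Danheiser α′-alkylation of the vinylogous ester: kinetic deprotonation at C6 and entry of allyl bromide anti to the pseudoaxial side chain on C7a give the 6,7a-trans product, which is also the thermodynamic epimer (equatorial allyl), so any cis isomer can be equilibrated with DBU.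

**Compound list**
1 | 1-bromo-2,4-dimethoxybenzene | COc1ccc(Br)c(OC)c1 | starting material
2 | (R)-β-butyrolactone, (4R)-4-methyloxetan-2-one | C[C@@H]1CC(=O)O1 | starting material
3 | 2,4-dimethoxyphenylmagnesium bromide | COc1ccc([Mg]Br)c(OC)c1 | intermediate
4 | (3S)-3-(2,4-dimethoxyphenyl)butanoic acid | C[C@H](c1ccc(OC)cc1OC)CC(=O)O | intermediate
5 | (3S)-3-(2,4-dihydroxyphenyl)butanoic acid | C[C@H](c1ccc(O)cc1O)CC(=O)O | intermediate
6 | (4S)-7-hydroxy-4-methyl-3,4-dihydro-2H-chromen-2-one | O=C1C[C@H](C)c2ccc(O)cc2O1 | intermediate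
7 | (4S,4aS)-4a-hydroxy-4-methyl-4,4a-dihydro-2H-chromene-2,7(3H)-dione | O=C1C[C@H](C)[C@]2(O)C=CC(=O)C=C2O1 | intermediate
8 | (4S,5S)-6-hydroxy-4-methyl-1-oxaspiro[4.5]deca-6,9-diene-2,8-dione | O=C1C=C[C@]2(OC(=O)C[C@@H]2C)C(O)=C1 | intermediate
9 | dipotassium (3S)-3-[(1S)-1-hydroxy-2-oxido-4-oxocyclohexa-2,5-dien-1-yl]butanoate | C1=C[C@]([C@@H](C)CC(=O)[O-])(O)C([O-])=CC1=O.[K+].[K+] | intermediate
10 | (3S)-3-[(7aS)-5-oxo-1,3-benzodioxol-7a(5H)-yl]butanoic acid | C1=C[C@]2([C@@H](C)CC(=O)O)OCOC2=CC1=O | intermediate
11 | (3S)-3-[(7aR)-5-oxo-6,7-dihydro-1,3-benzodioxol-7a(5H)-yl]butanoic acid | C1C[C@]2([C@@H](C)CC(=O)O)OCOC2=CC1=O | intermediate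
12 | 5-bromo-1,2,3-trimethoxybenzene | COc1cc(Br)cc(OC)c1OC | starting material
13 | (7aR)-7a-[(2S)-1-(3,4,5-trimethoxyphenyl)propan-2-yl]-7,7a-dihydro-1,3-benzodioxol-5(6H)-one | C1C[C@]2([C@@H](C)Cc3cc(OC)c(OC)c(OC)c3)OCOC2=CC1=O | intermediate
14 | lithium enolate of 13 (C5–O−, C5=C6) | [Li+].[O-]C1=CC[C@]2([C@@H](C)Cc3cc(OC)c(OC)c(OC)c3)OCOC2=C1 | intermediate
15 | (6R,7aR)-6-allyl-7a-[(2S)-1-(3,4,5-trimethoxyphenyl)propan-2-yl]-7,7a-dihydro-1,3-benzodioxol-5(6H)-one | C=CC[C@@H]1C[C@]2([C@@H](C)Cc3cc(OC)c(OC)c(OC)c3)OCOC2=CC1=O | target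

**Totals**
Total step count: 7. Longest linear sequence: 7 steps (1 and 2 to 15; 12 is bought).

**Three steps most likely to fail**

Step 3 (the proposed new step). The phenoxonium ion may instead lose the benzylic proton and aromatise to 7-hydroxy-4-methylcoumarin, which destroys the stereocentre, or the product may be overoxidised. The fallback uses known singlet-oxygen chemistry and sets out from 6. KHSO5 (as 2KHSO5·KHSO4·K2SO4) with NaHCO3 in aqueous MeCN generates singlet oxygen, which adds at the para carbon on the same face anti to the methyl group and gives (4S,4aS)-4a-hydroperoxy-4-methyl-4,4a-dihydro-2H-chromene-2,7(3H)-dione F1. Me2S reduces this to 7, and Et3N converts 7 into 8, where the route resumes.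

Step 4. The enolate may be alkylated at carbon or at the remote oxygen, and the carboxylate can also be alkylated. The fallback builds the bridge stepwise and sets out from 8. The lactone is opened with KOH in DMSO as before, but the tertiary alkoxide is capped with chloromethyl methyl sulfide, which after acidification gives (3S)-3-{(1S)-2-hydroxy-1-[(methylsulfanyl)methoxy]-4-oxocyclohexa-2,5-dien-1-yl}butanoic acid F2; this is isolable because the capped oxygen can no longer relactonise. MeOTf with 2,6-di-tert-butylpyridine then activates the thioacetal, and the oxocarbenium ion is trapped by the neighbouring enol oxygen, the only one within reach, to give 10.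

Step 6. A primary carboxylate is oxidised slowly, and radical side reactions may compete. The fallback is a thermal redox-active-ester coupling and sets out from 11. N-Hydroxyphthalimide and N,N'-diisopropylcarbodiimide give 1,3-dioxoisoindolin-2-yl (3S)-3-[(7aR)-5-oxo-6,7-dihydro-1,3-benzodioxol-7a(5H)-yl]butanoate F3. Separately, 12 is converted (Mg, then ZnCl2) into (3,4,5-trimethoxyphenyl)zinc chloride F4. A decarboxylative Negishi coupling of the two with NiCl2(dme)/dtbbpy in DMF/THF gives 13.

**Further compounds**
F1 | step 3 | (4S,4aS)-4a-hydroperoxy-4-methyl-4,4a-dihydro-2H-chromene-2,7(3H)-dione | O=C1C[C@H](C)[C@]2(OO)C=CC(=O)C=C2O1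
F2 | step 4 | (3S)-3-{(1S)-2-hydroxy-1-[(methylsulfanyl)methoxy]-4-oxocyclohexa-2,5-dien-1-yl}butanoic acid | C1=C[C@]([C@@H](C)CC(=O)O)(OCSC)C(O)=CC1=O
F3 | step 6 | 1,3-dioxoisoindolin-2-yl (3S)-3-[(7aR)-5-oxo-6,7-dihydro-1,3-benzodioxol-7a(5H)-yl]butanoate | C1C[C@]2([C@@H](C)CC(=O)ON3C(=O)c4ccccc4C3=O)OCOC2=CC1=O
F4 | step 6 | (3,4,5-trimethoxyphenyl)zinc chloride | COc1cc([Zn]Cl)cc(OC)c1OC
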